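**Retrosynthetic overview**
1. Oxolane numbering: O1, C2 (aryl), C3 (carries C9H2OH), C4 (aroyl), C5 (H2). Two features carry the plan. C5 is unsubstituted, so the O1–C5 unit is one hidden molecule of formaldehyde. The C2 aryl is cis to C9 on C3, the less stable arrangement, and an SN2-type opening of a trans-substituted cyclopropane produces exactly that.
2. C4–H is traced back to C4–C(=O)–O–C9, a γ-lactone cis-fused to the oxolane (3,7-dioxabicyclo[3.3.0]octan-2-one). It is excised last by hydrolysis and loss of CO2.
3. Key disconnection of O1–C2 and C4–C5: a formal (3+2) of formaldehyde with a 1-aroyl-6-aryl-3-oxabicyclo[3.1.0]hexan-2-one, in which the cyclopropane bond C2–C4 breaks.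
4. Cyclopropane and lactone arise together from the E-cinnamyl α-diazo-β-keto ester by enantioselective intramolecular cyclopropanation. The ester comes from the cinnamyl alcohol and ethyl aroylacetate.
5. Ring order: lactone and cyclopropane (one step), then the oxolane (cyclopropane consumed), then removal of the lactone.

Key step: step 5

Assumption: the sense of induction of the chiral cobalt porphyrin on this diazo ester is to be fixed by a pilot run; both ligand antipodes can be prepared, and the one that gives the (1R,5S,6R)-cyclopropane lactone is used.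

**Step 1**
Reactants: 1 methyl (E)-3-(3,4,5-trimethoxyphenyl)prop-2-enoate
Product: 2 (E)-3-(3,4,5-trimethoxyphenyl)prop-2-en-1-ol
Conditions: iBu2AlH (2.5 equiv), CH2Cl2, −78 → 0 °C; aq. potassium sodium tartrate
Reagents that add atoms: none
Why: The 1,2-reduction of an α,β-unsaturated ester with iBu2AlH should stop at the allylic alcohol and keep the E-alkene, whereas LiAlH4 on cinnamic acid derivatives tends to saturate the conjugated C=C as well.

**Step 2**
Reactants: 2 (E)-3-(3,4,5-trimethoxyphenyl)prop-2-en-1-ol; 3 ethyl 3-oxo-3-(3,4,5-trimethoxyphenyl)propanoate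
Product: 4 (E)-3-(3,4,5-trimethoxyphenyl)prop-2-en-1-yl 3-oxo-3-(3,4,5-trimethoxyphenyl)propanoate
Conditions: DMAP (0.3 equiv), toluene, reflux, EtOH removed over 4 Å MS
Reagents that add atoms: none
Why: DMAP-catalysed transesterification of a β-keto ester is driven by removal of ethanol and runs below the temperature at which the allyl β-keto ester would undergo Carroll rearrangement.

**Step 3**
Reactants: 4 (E)-3-(3,4,5-trimethoxyphenyl)prop-2-en-1-yl 3-oxo-3-(3,4,5-trimethoxyphenyl)propanoate
Product: 5 (E)-3-(3,4,5-trimethoxyphenyl)prop-2-en-1-yl 2-diazo-3-oxo-3-(3,4,5-trimethoxyphenyl)propanoate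
Conditions: p-ABSA (1.2 equiv), Et3N, MeCN, 0 °C → rt
Reagents that add atoms: 4-acetamidobenzenesulfonyl azide (p-ABSA), CC(=O)Nc1ccc(cc1)S(=O)(=O)N=[N+]=[N-]
Why: Regitz diazo transfer to the activated methylene of a 1,3-dicarbonyl compound needs only an amine base and leaves the alkene and aryl ethers untouched.

**Step 4**
Reactants: 5 (E)-3-(3,4,5-trimethoxyphenyl)prop-2-en-1-yl 2-diazo-3-oxo-3-(3,4,5-trimethoxyphenyl)propanoate
Product: 6 (1R,5S,6R)-1-(3,4,5-trimethoxybenzoyl)-6-(3,4,5-trimethoxyphenyl)-3-oxabicyclo[3.1.0]hexan-2-one (aryl exo: trans to C4H2 of the bicycle, cis to the aroyl group)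
Conditions: [Co(3,5-DiMes-QingPhyrin)] (2 mol %), toluene, rt → 40 °C, N2
Reagents that add atoms: none
Why: Intramolecular cyclopropanation by metalloradical catalysis with a D2-symmetric chiral porphyrin of divalent cobalt is established for allyl α-acyl-, α-cyano- and α-nitrodiazoacetates, a doubly acceptor-substituted class on which chiral dirhodium carboxylates induce poorly; lactone and cyclopropane form together, the amide-lined ligand pocket selects the alkene face and so fixes C1 and C5 of the bicycle (future C4 and C3), and the E-alkene places the aryl group at C6 (future C2) exo.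

**Step 5**
Reactants: 6 (1R,5S,6R)-1-(3,4,5-trimethoxybenzoyl)-6-(3,4,5-trimethoxyphenyl)-3-oxabicyclo[3.1.0]hexan-2-one; 7 formaldehyde (monomer, cracked from dried commercial paraformaldehyde)
Product: 9 (1S,5S,6S)-1-(3,4,5-trimethoxybenzoyl)-6-(3,4,5-trimethoxyphenyl)-3,7-dioxabicyclo[3.3.0]octan-2-one, via oxocarbenium enolate 8 (not isolated)
Conditions: Sn(OTf)2 (20 mol %), CH2O gas (from paraformaldehyde, 150 °C, about 10 equiv), 4 Å MS, CH2Cl2, −40 → 0 °C, quench at full conversion
Reagents that add atoms: none
Why: Proposed new method: Sn(OTf)2 should chelate the ketone and lactone carbonyl oxygens of 6 and polarise C2–C4, the only cyclopropane bond that is both benzylic and doubly acceptor-substituted, so that the oxygen of 7 attacks C2 from the rear of that bond (O1–C2) and the tin enolate of 8 then adds through C4 to the CH2=O+ carbon (C4–C5). The closest known reaction type is the Lewis-acid-catalysed (3+2) annulation of 2-arylcyclopropane-1,1-diesters with aryl, alkenyl and alkyl aldehydes, which transfers chirality with clean inversion at the aryl-bearing carbon; new here are formaldehyde as partner and a ketone/lactone acceptor pair on a bicyclic cyclopropane. The single ring closed is the oxolane, by a 5-(enolexo)-endo-trig aldol-type attack on the oxocarbenium ion, the same mode that operates in the known annulations. C2 is set by inversion of the 6R benzylic centre, so the aryl group that was trans to C9 on the cyclopropane ends cis to C9 on the oxolane; quaternary C4 is set by the lactone, because the short O1–C2–C3 tether can bring C5 only to the enolate face on which C2 stands and hence only the cis-fused bicycle can form; C3 is untouched and carries the absolute configuration through. The step needs concerted opening instead of free ionisation, attack at C2 and not at C3, and capture by 7 ahead of Cloke–Wilson-type closure to a 2,3-dihydrofuran: the trimethoxyphenyl ring (twisted 4-methoxy, two inductively withdrawing meta-methoxy groups) is only a moderate cation stabiliser, the strain of the bicyclo[3.1.0] core lowers the barrier of the SN2-like path, only C2 is benzylic, and the ketone oxygen cannot reach the rear of C2–C4 without prior ionisation, while excess monomeric 7 at low temperature favours the bimolecular event.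

**Step 6**
Reactants: 9 (1S,5S,6S)-1-(3,4,5-trimethoxybenzoyl)-6-(3,4,5-trimethoxyphenyl)-3,7-dioxabicyclo[3.3.0]octan-2-one
Product: 12 [(3R,4S,5S)-4-(hydroxymethyl)-5-(3,4,5-trimethoxyphenyl)oxolan-3-yl](3,4,5-trimethoxyphenyl)methanone, via hydroxy keto acid 10 (not isolated), via enol 11 (not isolated)
Conditions: LiOH·H2O (1.5 equiv), THF/H2O, 0 °C; AcOH to pH 4, 45 °C; extractive work-up, then DBU (10 mol %), CH2Cl2, rt
Reagents that add atoms: lithium hydroxide, [Li+].[OH-] (its oxygen enters 10 and leaves again with CO2)
Why: Acyl–oxygen saponification of the strained γ-lactone frees C9 as CH2OH and gives β-keto acid 10, which on mild acidification should lose CO2 through the cyclic six-centre transition state (β-keto acid decarboxylation) to enol 11; ketonisation under equilibrating conditions places the aroyl group at C4 trans to the C3 hydroxymethyl group (thermodynamic control), C2 and C3 are not touched, and β-elimination of O1 is the reverse of a 5-endo-trig closure and should stay slow.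

**Compound list**
1 | methyl (E)-3-(3,4,5-trimethoxyphenyl)prop-2-enoate | COC(=O)/C=C/c1cc(OC)c(OC)c(OC)c1 | starting material
2 | (E)-3-(3,4,5-trimethoxyphenyl)prop-2-en-1-ol | OC/C=C/c1cc(OC)c(OC)c(OC)c1 | intermediate
3 | ethyl 3-oxo-3-(3,4,5-trimethoxyphenyl)propanoate | CCOC(=O)CC(=O)c1cc(OC)c(OC)c(OC)c1 | starting material
4 | (E)-3-(3,4,5-trimethoxyphenyl)prop-2-en-1-yl 3-oxo-3-(3,4,5-trimethoxyphenyl)propanoate | O=C(CC(=O)c1cc(OC)c(OC)c(OC)c1)OC/C=C/c1cc(OC)c(OC)c(OC)c1 | intermediate
5 | (E)-3-(3,4,5-trimethoxyphenyl)prop-2-en-1-yl 2-diazo-3-oxo-3-(3,4,5-trimethoxyphenyl)propanoate | O=C(OC/C=C/c1cc(OC)c(OC)c(OC)c1)C(=[N+]=[N-])C(=O)c1cc(OC)c(OC)c(OC)c1 | intermediate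
6 | (1R,5S,6R)-1-(3,4,5-trimethoxybenzoyl)-6-(3,4,5-trimethoxyphenyl)-3-oxabicyclo[3.1.0]hexan-2-one | O=C(c1cc(OC)c(OC)c(OC)c1)[C@]12C(=O)OC[C@H]1[C@@H]2c1cc(OC)c(OC)c(OC)c1 | intermediate
7 | formaldehyde | C=O | starting material
8 | (4S)-4-[(S)-(methylideneoxonio)(3,4,5-trimethoxyphenyl)methyl]-3-[(Z)-oxido(3,4,5-trimethoxyphenyl)methylidene]oxolan-2-one, drawn without tin | C=[O+][C@H](c1cc(OC)c(OC)c(OC)c1)[C@@H]1COC(=O)/C1=C(\[O-])c1cc(OC)c(OC)c(OC)c1 | intermediate
9 | (1S,5S,6S)-1-(3,4,5-trimethoxybenzoyl)-6-(3,4,5-trimethoxyphenyl)-3,7-dioxabicyclo[3.3.0]octan-2-one (cis-fused, 6-aryl cis to C4H2) | O=C(c1cc(OC)c(OC)c(OC)c1)[C@]1(CO[C@H](c2cc(OC)c(OC)c(OC)c2)[C@@H]1CO2)C2=O | intermediate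
10 | (3S,4S,5S)-4-(hydroxymethyl)-3-(3,4,5-trimethoxybenzoyl)-5-(3,4,5-trimethoxyphenyl)oxolane-3-carboxylic acid | O=C(c1cc(OC)c(OC)c(OC)c1)[C@@]1(C(=O)O)CO[C@H](c2cc(OC)c(OC)c(OC)c2)[C@@H]1CO | intermediate
11 | [(4S,5S)-4-(hydroxymethyl)-5-(3,4,5-trimethoxyphenyl)oxolan-3-ylidene](3,4,5-trimethoxyphenyl)methanol (enol, double-bond geometry not defined) | OC(c1cc(OC)c(OC)c(OC)c1)=C1CO[C@H](c2cc(OC)c(OC)c(OC)c2)[C@@H]1CO | intermediate
12 | [(3R,4S,5S)-4-(hydroxymethyl)-5-(3,4,5-trimethoxyphenyl)oxolan-3-yl](3,4,5-trimethoxyphenyl)methanone | COc1cc(C(=O)[C@H]2CO[C@H](c3cc(OC)c(OC)c(OC)c3)[C@@H]2CO)cc(OC)c1OC | target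

**Total step count:** 6
**Longest linear sequence:** 6 steps (1 → 2 → 4 → 5 → 6 → 9 → 12)

**Steps most likely to fail**

1. **Step 5.**
   - What may go wrong: formaldehyde may oligomerise on the Lewis acid or attack too slowly. The activated cyclopropane then drifts into ionisation (loss of the inversion at C2) or isomerises through capture by its own ketone oxygen. More than one formaldehyde unit may also be taken up, and the electron-rich donor ring may be hydroxymethylated.
   - Fallback: it sets out from 6 and returns at 9. The annulation is run with (E)-cinnamaldehyde under Sn(OTf)2 in CH2Cl2. Cinnamaldehyde belongs to the most nucleophilic aldehyde class for which this (3+2) reaction is established. This should give the 8-styryl bicycle F1, with the styryl group expected cis to the 6-aryl group; its configuration is of no consequence.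
   - Lemieux–Johnson cleavage (OsO4 cat., NaIO4, 2,6-lutidine, dioxane/H2O) should then give the 8-carbaldehyde F2.
   - Tsuji–Wilkinson decarbonylation with RhCl(PPh3)3 (1 equiv, toluene, reflux) removes the extra carbon and the C5 stereocentre to give 9. The rhodium alkyl has no β-hydrogen, because its neighbours are quaternary C4 and O1.

2. **Step 6.**
   - What may go wrong: hydroxide may attack the aryl ketone (retro-Claisen loss of the aroyl group). Relactonisation may outrun decarboxylation after acidification. Equilibration at C4 may remain incomplete.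
   - Fallback: it sets out from 9 and returns at 12, and removes the surplus carbon as formaldehyde instead of CO2. LiAlH4 (THF, 0 °C) reduces lactone and ketone to the triol F3, a mixture of carbinol epimers that does not matter.
   - DDQ (CH2Cl2, rt) oxidises only the electron-rich benzylic carbinol and gives the bis(hydroxymethyl) ketone F4, in which the former lactone carbon is a CH2OH group on quaternary C4.
   - K2CO3 in MeOH then triggers retro-aldol loss of that group. The enolate is protonated under the same equilibrating conditions to give 12.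

3. **Step 4.**
   - What may go wrong: face selection on the bulky, electron-rich aroyl diazo ester may be insufficient, diazo activation may be sluggish, and the ligand is laborious to obtain.
   - Fallback: it sets out from 5 and returns at 6, and replaces asymmetric catalysis by resolution. Rh2(esp)2 (0.5 mol %, CH2Cl2, reflux) should give the exo-aryl cyclopropane lactone as the racemate, that is 6 together with its antipode F5.
   - The two are separated by preparative chromatography on a chiral stationary phase (immobilised amylose tris(3,5-dimethylphenylcarbamate), supercritical CO2/MeOH). Crystallisation can raise the purity of 6 further.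

**Further compounds**
F1 | step 5 | (1S,5S,6S,8S)-8-[(E)-2-phenylethenyl]-1-(3,4,5-trimethoxybenzoyl)-6-(3,4,5-trimethoxyphenyl)-3,7-dioxabicyclo[3.3.0]octan-2-one | O=C(c1cc(OC)c(OC)c(OC)c1)[C@]1([C@H](/C=C/c2ccccc2)O[C@H](c2cc(OC)c(OC)c(OC)c2)[C@@H]1CO2)C2=O
F2 | step 5 | (1S,5S,6S,8R)-8-formyl-1-(3,4,5-trimethoxybenzoyl)-6-(3,4,5-trimethoxyphenyl)-3,7-dioxabicyclo[3.3.0]octan-2-one | O=C(c1cc(OC)c(OC)c(OC)c1)[C@]1([C@H](C=O)O[C@H](c2cc(OC)c(OC)c(OC)c2)[C@@H]1CO2)C2=O
F3 | step 6 | [(3S,4S,5S)-3,4-bis(hydroxymethyl)-5-(3,4,5-trimethoxyphenyl)oxolan-3-yl](3,4,5-trimethoxyphenyl)methanol (carbinol epimers) | OC(c1cc(OC)c(OC)c(OC)c1)[C@@]1(CO)CO[C@H](c2cc(OC)c(OC)c(OC)c2)[C@@H]1CO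
F4 | step 6 | [(3S,4S,5S)-3,4-bis(hydroxymethyl)-5-(3,4,5-trimethoxyphenyl)oxolan-3-yl](3,4,5-trimethoxyphenyl)methanone | O=C(c1cc(OC)c(OC)c(OC)c1)[C@@]1(CO)CO[C@H](c2cc(OC)c(OC)c(OC)c2)[C@@H]1CO
F5 | step 4 | (1S,5R,6S)-1-(3,4,5-trimethoxybenzoyl)-6-(3,4,5-trimethoxyphenyl)-3-oxabicyclo[3.1.0]hexan-2-one | O=C(c1cc(OC)c(OC)c(OC)c1)[C@@]12C(=O)OC[C@@H]1[C@H]2c1cc(OC)c(OC)c(OC)c1
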